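**Retrosynthetic overview**
1. Target ⇐ neutral hydrogenolysis (aryl O‑Bn, 7‑O‑BOM) ⇐ acylation of the free 6‑OH with 4‑(benzyloxy)benzoyl chloride (three steps from 4‑bromophenol).
2. 8α,9α‑Epoxide ⇐ 6‑OH‑directed vanadium epoxidation; seven‑membered ring ⇐ ring‑closing metathesis forming C8=C9 (allyl on C1, isopropenyl on C7).
3. C6–C7 bond and the 6,7‑syn diol pattern ⇐ (Z)‑γ‑alkoxyallylboration of a C6 aldehyde with a methacrolein‑derived stannane (two steps).
4. Cyclopentane stereotriad ⇐ i‑Pr addition to a C4 ketone; C5–C6 and C1–C10 bonds (quaternary C1) ⇐ cobalt‑catalysed silicon‑tethered radical cyclisation/allyl cross‑coupling on (S)‑3‑methylcyclopent‑2‑enol.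
5. Ring order: cyclopentane (from 3‑methylcyclopent‑2‑enone) → transient oxasilolane → seven‑membered ring by metathesis → epoxide.

Assumption: daucane locants are used throughout, also for monocyclic intermediates (C1 angular‑CH3 carbon, C2/C3 ring CH2, C4 isopropyl carbinol, C5 ring‑fusion CH, C6–C10 seven‑membered ring; β = face of the angular methyl), and a stage run on crude, unpurified material is counted inside one step.

**Route**

Step 1
Reactants: 1 3-methylcyclopent-2-en-1-one
Product: 2 (S)-3-methylcyclopent-2-en-1-ol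
Conditions: (R)-Me-CBS (10 mol %), catecholborane, toluene, −78 °C
Reagents that add atoms: none
Why: Corey–Bakshi–Shibata reduction, in which the oxazaborolidine–borane complex treats the enone arm as the large group and delivers hydride 1,2 to one face, sets C4 as (S), the centre that later controls C5 and C1.

Step 2
Reactants: 2 (S)-3-methylcyclopent-2-en-1-ol
Product: 3 (S)-(bromomethyl)dimethyl[(3-methylcyclopent-2-en-1-yl)oxy]silane
Conditions: BrCH2SiMe2Cl, Et3N, DMAP (cat.), CH2Cl2, 0 °C
Reagents that add atoms: (bromomethyl)chlorodimethylsilane C[Si](C)(Cl)CBr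
Why: Base‑mediated O‑silylation of a secondary alcohol installs the Stork–Nishiyama (bromomethyl)silyl tether without touching the stereocentre.

Step 3
Reactants: 3 (S)-(bromomethyl)dimethyl[(3-methylcyclopent-2-en-1-yl)oxy]silane
Product: 4 (3aR,4R,6aS)-2,2,4-trimethyl-4-(prop-2-en-1-yl)hexahydro-2H-cyclopenta[d][1,2]oxasilole
Conditions: CoCl2(dppp) (10 mol %), allylMgCl (2.5 equiv), THF, −40 → 0 °C
Reagents that add atoms: allylmagnesium chloride C=CC[Mg]Cl
Why: Proposed new method: a low‑valent cobalt–allyl species transfers one electron to the C–Br bond, the α‑silyl radical closes 5‑exo onto C5 of the trisubstituted alkene from the face of the tethering oxygen (cis‑fused oxasilolane, sets C5), and the tertiary C1 radical is captured by allyl–cobalt and reductively eliminated anti to the new C5–CH2 bond (quaternary C1, allyl trans to C6, methyl cis); the closest known reactions are the cobalt‑catalysed radical cyclisation/Grignard cross‑coupling of bromoacetals and (bromomethyl)silyl ethers ending at primary or secondary carbons and the cobalt‑catalysed allylation of tertiary alkyl halides, and their merger on a silicon‑tethered trisubstituted cycloalkene to build a quaternary stereocentre is new.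

Step 4
Reactants: 4 (3aR,4R,6aS)-2,2,4-trimethyl-4-(prop-2-en-1-yl)hexahydro-2H-cyclopenta[d][1,2]oxasilole
Product: 5 (2R,3R)-2-[(hydroxydimethylsilyl)methyl]-3-methyl-3-(prop-2-en-1-yl)cyclopentan-1-one
Conditions: CrO3, H2SO4, acetone/H2O, 0 °C
Reagents that add atoms: water O
Why: Jones oxidation applied directly to a silyl ether, in which aqueous acid opens the cyclic Si–O bond and Cr(VI) oxidises the freed secondary alcohol while the C–Si bond stays as a masked primary hydroxyl, creates no stereocentre and leaves C5 as the more stable epimer (side chain trans to allyl).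

Step 5
Reactants: 5 (2R,3R)-2-[(hydroxydimethylsilyl)methyl]-3-methyl-3-(prop-2-en-1-yl)cyclopentan-1-one
Product: 7 (1R,2S,3R)-2-(hydroxymethyl)-3-methyl-1-(propan-2-yl)-3-(prop-2-en-1-yl)cyclopentan-1-ol, via hydroxy silanol 6 (not isolated)
Conditions: i-PrLi (3 equiv), CeCl3, THF, −78 °C; aqueous work-up, then crude: KF, KHCO3, 30 % H2O2, THF/MeOH, 45 °C
Reagents that add atoms: isopropyllithium CC(C)[Li]; hydrogen peroxide OO
Why: Organocerium (Imamoto) 1,2‑addition to the hindered, enolisable cyclopentanone occurs anti to the adjacent C5 side chain and sets C4 (4β‑OH, 4α‑iPr), and Tamao–Fleming oxidation then turns the C–Si bond into the primary C6–OH.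

Step 6
Reactants: 8 methacrolein
Product: 10 {1-[(benzyloxy)methoxy]-2-methylprop-2-en-1-yl}tributylstannane (racemic), via lithium alkoxide 9 (not isolated)
Conditions: Bu3SnH, LDA, THF, 0 → −78 °C; 8, −78 °C; then BOMCl, −78 → 0 °C
Reagents that add atoms: tributyltin hydride CCCC[SnH](CCCC)CCCC; benzyl chloromethyl ether ClCOCc1ccccc1
Why: 1,2‑Addition of tributylstannyllithium to the enal and O‑alkylation of the alkoxide (Still‑type α‑alkoxystannane synthesis) give a racemic centre that is erased in step 7.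

Step 7
Reactants: 10 {1-[(benzyloxy)methoxy]-2-methylprop-2-en-1-yl}tributylstannane
Product: 11 {(2Z)-3-[(benzyloxy)methoxy]-2-methylprop-2-en-1-yl}tributylstannane
Conditions: BF3·OEt2 (1 equiv), CH2Cl2, −78 °C
Reagents that add atoms: none
Why: The Lewis‑acid‑promoted 1,3‑stannyl shift of an α‑alkoxyallylstannane (Marshall isomerisation), driven by the conjugated enol ether and a primary C–Sn bond, gives the (Z)‑γ‑alkoxyallylstannane without any strong base that could attack the BOM group.

Step 8
Reactants: 7 (1R,2S,3R)-2-(hydroxymethyl)-3-methyl-1-(propan-2-yl)-3-(prop-2-en-1-yl)cyclopentan-1-ol; 11 {(2Z)-3-[(benzyloxy)methoxy]-2-methylprop-2-en-1-yl}tributylstannane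
Product: 15 (1R,2S,3R)-2-{(1R,2R)-2-[(benzyloxy)methoxy]-1-hydroxy-3-methylbut-3-en-1-yl}-3-methyl-1-(propan-2-yl)-3-(prop-2-en-1-yl)cyclopentan-1-ol, via aldehyde 12 (not isolated), via allyllithium 13 (not isolated), via allylborane 14 (not isolated)
Conditions: 7: TEMPO (10 mol %), PhI(OAc)2, CH2Cl2, rt, crude; 11 (2.5 equiv): n-BuLi, THF, −78 °C; (−)-Ipc2BOMe; BF3·OEt2; then crude aldehyde, −78 °C → rt; NaOH, H2O2
Reagents that add atoms: none
Why: TEMPO/PhI(OAc)2 oxidises only the primary alcohol, and Brown (Z)‑γ‑alkoxyallylboration through a chair Zimmerman–Traxler transition state on the Si face of the C6 aldehyde (chosen by the (+)‑α‑pinene‑derived Ipc groups) sets C6 (6α‑OH) and C7 (7β‑OBOM) as the syn pair under reagent control and turns the minor enantiomer left from step 1 into a separable diastereomer.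

Step 9
Reactants: 15 (1R,2S,3R)-2-{(1R,2R)-2-[(benzyloxy)methoxy]-1-hydroxy-3-methylbut-3-en-1-yl}-3-methyl-1-(propan-2-yl)-3-(prop-2-en-1-yl)cyclopentan-1-ol
Product: 16 7β-[(benzyloxy)methoxy]dauc-8-ene-4β,6α-diol
Conditions: Grubbs II (5 mol %), CH2Cl2 (5 mM), 40 °C
Reagents that add atoms: none
Why: Ring‑closing olefin metathesis between the allyl and isopropenyl groups, driven by loss of ethene, closes the seven‑membered ring as the ring‑constrained trisubstituted C8=C9 alkene without changing any stereocentre.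

Step 10
Reactants: 16 7β-[(benzyloxy)methoxy]dauc-8-ene-4β,6α-diol
Product: 17 7β-[(benzyloxy)methoxy]-8α,9α-epoxydaucane-4β,6α-diol
Conditions: VO(acac)2 (5 mol %), t-BuOOH (1.5 equiv), CH2Cl2, 0 °C → rt
Reagents that add atoms: tert-butyl hydroperoxide CC(C)(C)OO
Why: In this hydroxyl‑directed vanadium‑catalysed epoxidation the homoallylic 6α‑OH binds the vanadium peroxide and delivers oxygen to the α‑face of C8=C9, which is also the face away from the angular methyl and the 7β‑OBOM group (sets C8 and C9).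

Step 11
Reactants: 18 4-bromophenol
Product: 19 1-(benzyloxy)-4-bromobenzene
Conditions: BnBr, K2CO3, DMF, 60 °C
Reagents that add atoms: benzyl bromide BrCc1ccccc1
Why: Williamson ether synthesis on the phenoxide.

Step 12
Reactants: 19 1-(benzyloxy)-4-bromobenzene
Product: 21 4-(benzyloxy)benzoic acid, via aryllithium 20 (not isolated)
Conditions: n-BuLi, THF, −78 °C; CO2; aq. HCl
Reagents that add atoms: carbon dioxide O=C=O
Why: Bromine–lithium exchange followed by carboxylation of the aryllithium.

Step 13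
Reactants: 21 4-(benzyloxy)benzoic acid
Product: 22 4-(benzyloxy)benzoyl chloride
Conditions: (COCl)2, DMF (cat.), CH2Cl2, 0 °C → rt
Reagents that add atoms: oxalyl chloride ClC(=O)C(=O)Cl
Why: Acid chloride formation with oxalyl chloride under DMF (Vilsmeier‑type) catalysis.

Step 14
Reactants: 17 7β-[(benzyloxy)methoxy]-8α,9α-epoxydaucane-4β,6α-diol; 22 4-(benzyloxy)benzoyl chloride
Product: 23 7β-[(benzyloxy)methoxy]-8α,9α-epoxy-4β-hydroxydaucan-6α-yl 4-(benzyloxy)benzoate
Conditions: 22 (1.5 equiv), Et3N, DMAP (0.2 equiv), CH2Cl2, 0 °C → rt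
Reagents that add atoms: none
Why: DMAP‑catalysed acylation (acylpyridinium transfer) takes the only free secondary hydroxyl, 6‑OH, while the tertiary 4‑OH is inert and C6 keeps its configuration because its C–O bond is not broken.

Step 15
Reactants: 23 7β-[(benzyloxy)methoxy]-8α,9α-epoxy-4β-hydroxydaucan-6α-yl 4-(benzyloxy)benzoate
Product: 24 8α,9α-epoxy-4β,7β-dihydroxydaucan-6α-yl 4-hydroxybenzoate (CNP0290052.1)
Conditions: H2 (1 atm), Pd(OH)2/C, EtOAc, rt
Reagents that add atoms: none
Why: Palladium‑catalysed hydrogenolysis cleaves the aryl benzyl ether and the BOM acetal under neutral conditions, so the trisubstituted epoxide, the ester and the tertiary alcohol survive and neither 6→7 acyl migration nor Payne rearrangement can occur.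

**Compound list**
1 | 3-methylcyclopent-2-en-1-one | CC1=CC(=O)CC1 | starting material
2 | (S)-3-methylcyclopent-2-en-1-ol | CC1=C[C@@H](O)CC1 | intermediate
3 | (S)-(bromomethyl)dimethyl[(3-methylcyclopent-2-en-1-yl)oxy]silane | CC1=C[C@@H](O[Si](C)(C)CBr)CC1 | intermediate
4 | (3aR,4R,6aS)-2,2,4-trimethyl-4-(prop-2-en-1-yl)hexahydro-2H-cyclopenta[d][1,2]oxasilole (cis-fused) | C=CC[C@@]1(C)CC[C@@H]2O[Si](C)(C)C[C@H]12 | intermediate
5 | (2R,3R)-2-[(hydroxydimethylsilyl)methyl]-3-methyl-3-(prop-2-en-1-yl)cyclopentan-1-one | C=CC[C@@]1(C)CCC(=O)[C@@H]1C[Si](C)(C)O | intermediate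
6 | (1R,2R,3R)-2-[(hydroxydimethylsilyl)methyl]-3-methyl-1-(propan-2-yl)-3-(prop-2-en-1-yl)cyclopentan-1-ol | C=CC[C@@]1(C)CC[C@@](O)(C(C)C)[C@@H]1C[Si](C)(C)O | intermediate
7 | (1R,2S,3R)-2-(hydroxymethyl)-3-methyl-1-(propan-2-yl)-3-(prop-2-en-1-yl)cyclopentan-1-ol | C=CC[C@@]1(C)CC[C@@](O)(C(C)C)[C@@H]1CO | intermediate
8 | methacrolein (2-methylprop-2-enal) | CC(=C)C=O | starting material
9 | lithium 2-methyl-1-(tributylstannyl)prop-2-en-1-olate (racemic) | CCCC[Sn](CCCC)(CCCC)C(O[Li])C(C)=C | intermediate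
10 | {1-[(benzyloxy)methoxy]-2-methylprop-2-en-1-yl}tributylstannane (racemic) | CCCC[Sn](CCCC)(CCCC)C(OCOCc1ccccc1)C(C)=C | intermediate
11 | {(2Z)-3-[(benzyloxy)methoxy]-2-methylprop-2-en-1-yl}tributylstannane | CCCC[Sn](CCCC)(CCCC)C/C(C)=C\OCOCc1ccccc1 | intermediate
12 | (1R,2R,5R)-2-hydroxy-5-methyl-2-(propan-2-yl)-5-(prop-2-en-1-yl)cyclopentane-1-carbaldehyde | C=CC[C@@]1(C)CC[C@@](O)(C(C)C)[C@@H]1C=O | intermediate
13 | {(2Z)-3-[(benzyloxy)methoxy]-2-methylprop-2-en-1-yl}lithium | [Li]C/C(C)=C\OCOCc1ccccc1 | intermediate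
14 | B-{(2Z)-3-[(benzyloxy)methoxy]-2-methylprop-2-en-1-yl}diisopinocampheylborane (Ipc from (+)-α-pinene) | C(/C(C)=C\OCOCc1ccccc1)B([C@@H]1C[C@@H]2C[C@H]([C@H]1C)C2(C)C)[C@@H]1C[C@@H]2C[C@H]([C@H]1C)C2(C)C | intermediate
15 | (1R,2S,3R)-2-{(1R,2R)-2-[(benzyloxy)methoxy]-1-hydroxy-3-methylbut-3-en-1-yl}-3-methyl-1-(propan-2-yl)-3-(prop-2-en-1-yl)cyclopentan-1-ol | C=CC[C@@]1(C)CC[C@@](O)(C(C)C)[C@@H]1[C@@H](O)[C@H](OCOCc1ccccc1)C(C)=C | intermediate
16 | 7β-[(benzyloxy)methoxy]dauc-8-ene-4β,6α-diol (1β-CH3, 5α-H, trans-fused) | CC(C)[C@]1(O)CC[C@]2(C)CC=C(C)[C@@H](OCOCc3ccccc3)[C@H](O)[C@H]21 | intermediate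
17 | 7β-[(benzyloxy)methoxy]-8α,9α-epoxydaucane-4β,6α-diol | CC(C)[C@]1(O)CC[C@]2(C)C[C@@H]3O[C@]3(C)[C@@H](OCOCc3ccccc3)[C@H](O)[C@H]21 | intermediate
18 | 4-bromophenol | Oc1ccc(Br)cc1 | starting material
19 | 1-(benzyloxy)-4-bromobenzene | Brc1ccc(OCc2ccccc2)cc1 | intermediate
20 | [4-(benzyloxy)phenyl]lithium | [Li]c1ccc(OCc2ccccc2)cc1 | intermediate
21 | 4-(benzyloxy)benzoic acid | OC(=O)c1ccc(OCc2ccccc2)cc1 | intermediate
22 | 4-(benzyloxy)benzoyl chloride | ClC(=O)c1ccc(OCc2ccccc2)cc1 | intermediate
23 | 7β-[(benzyloxy)methoxy]-8α,9α-epoxy-4β-hydroxydaucan-6α-yl 4-(benzyloxy)benzoate | CC(C)[C@]1(O)CC[C@]2(C)C[C@@H]3O[C@]3(C)[C@@H](OCOCc3ccccc3)[C@H](OC(=O)c3ccc(OCc4ccccc4)cc3)[C@H]21 | intermediate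
24 | 8α,9α-epoxy-4β,7β-dihydroxydaucan-6α-yl 4-hydroxybenzoate (CNP0290052.1) | CC(C)[C@]1(O)CC[C@]2(C)C[C@@H]3O[C@]3(C)[C@@H](O)[C@H](OC(=O)c3ccc(O)cc3)[C@H]21 | target

**Step count**
Total step count: 15. Longest linear sequence: 10 steps (steps 1, 2, 3, 4, 5, 8, 9, 10, 14, 15).

**Three steps most likely to fail**

Step 3 (the new cobalt cascade). The risks are allylation of the α‑silyl radical before ring closure, β‑hydride loss from the tertiary alkylcobalt, and Grignard attack at silicon. The fallback uses known chemistry and sets out from 3: the same two bonds are made as a tin radical chain with allyltributylstannane (4 equiv), AIBN, benzene, 80 °C (Stork–Nishiyama silicon‑tethered 5‑exo cyclisation followed by Keck allyl transfer to the tertiary radical, again anti to the C5–CH2 bond). It comes back to the route at 4; no new compound is made (F0).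

Step 8 (oxidation and alkoxyallylboration). The aldehyde is α‑branched between two quaternary carbons, the bulky Ipc2B reagent may add slowly, and a simple Felkin model of the substrate predicts the opposite face, so the pairing may be mismatched. The fallback sets out from 7 (oxidised to 12 as before) and 11 and replaces the boron reagent by chelation control: MgBr2·OEt2 (3 equiv), CH2Cl2, −20 °C, then stannane 11 (Keck–Marshall SE2′ addition through an open transition state). Magnesium bridges the aldehyde oxygen and the 4‑OH, the stannane attacks the chelate anti to C1, which is the required 6R sense, and the (Z)‑enol ether again gives the 6,7‑syn pair. It comes back to the route at 15; no new compound is made (F0).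

Step 10 (directed epoxidation). The risks are weak direction by a homoallylic hydroxyl, interference by the tertiary 4‑OH, and transannular opening of the new epoxide by the cis 6‑OH. The fallback sets out from 16 and inverts the order: acylation with 22 (Et3N, DMAP, CH2Cl2) gives 7β-[(benzyloxy)methoxy]-4β-hydroxydauc-8-en-6α-yl 4-(benzyloxy)benzoate F1. Undirected Prilezhaev epoxidation (mCPBA, NaHCO3, CH2Cl2, 0 °C) then attacks the α‑face, since the β‑face is blocked by the angular methyl and the 7β‑OBOM group. It comes back to the route at 23.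

**Further compounds**
F0 | step 3 | none | none
F0 | step 8 | none | none
F1 | step 10 | 7β-[(benzyloxy)methoxy]-4β-hydroxydauc-8-en-6α-yl 4-(benzyloxy)benzoate | CC(C)[C@]1(O)CC[C@]2(C)CC=C(C)[C@@H](OCOCc3ccccc3)[C@H](OC(=O)c3ccc(OCc4ccccc4)cc3)[C@H]21
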